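Ring A is built, not acylated. In ring A the C2 and C4 hydroxyls are 1,3-related and C5 carries the prenyl group, which is the oxygen and carbon pattern of a γ-prenylated acetoacetate, while the ketone-bearing C1 and the unsubstituted C6 correspond to a terminal ynone. The disconnection therefore cuts C1–C2 and C5–C6. One Diels–Alder reaction between a 4-prenyl 1-methoxy-1,3-bis(trimethylsilyloxy)diene and an ethynyl ketone that already carries the finished, TBS-protected ring B closes ring A; loss of methanol aromatises it with all four substituents correctly placed. Fluoride then frees the last phenol.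

Key step: step 8

Assumption: cudraphenone B has no stereocentre and both side-chain olefins end in a CMe2 group, so it is achiral and the single-enantiomer requirement is met without a stereocontrolling step. The transient stereocentres in 13 and 15 are destroyed again.

Step 1
Reactants: 1 methyl acetoacetate; 2 prenyl bromide
Product: 4 methyl 7-methyl-3-oxooct-6-enoate, via acetoacetate dianion 3 (not isolated)
Conditions: NaH, THF, 0 °C; n-BuLi, 0 °C; then 2, 0 °C→rt; aq HCl work-up
Reagents that add atoms: none
Why: γ-Alkylation of a β-keto ester dianion: the more basic terminal carbanion of 3 is alkylated by the allylic bromide (SN2), which puts the prenyl group on the carbon that becomes C5 of ring A.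

Step 2
Reactants: 4 methyl 7-methyl-3-oxooct-6-enoate
Product: 5 methyl 7-methyl-3-(trimethylsilyloxy)octa-2,6-dienoate (2E/2Z mixture)
Conditions: TMSCl, Et3N, toluene, rt
Reagents that add atoms: chlorotrimethylsilane, C[Si](C)(C)Cl
Why: Amine-mediated O-silylation of the enolised β-keto ester (silyl enol ether formation) removes the acidic C2 methylene, so the strong base of the next step can only take a γ-hydrogen.

Step 3
Reactants: 5 methyl 7-methyl-3-(trimethylsilyloxy)octa-2,6-dienoate
Product: 7 (1Z,3Z)-1-methoxy-7-methyl-1,3-bis(trimethylsilyloxy)octa-1,3,6-triene, via lithium dienolate 6 (not isolated)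
Conditions: LDA, THF, −78 °C; TMSCl, −78 °C→rt; filtered from LiCl under argon and used directly
Reagents that add atoms: chlorotrimethylsilane, C[Si](C)(C)Cl
Why: Kinetic γ-deprotonation of the β-silyloxy enoate gives the extended dienolate 6, which the silyl chloride traps on oxygen (vinylogous silyl ketene acetal formation); the isomer with the prenyl chain pointing away from C2 is expected, and the C1 geometry is irrelevant because that carbon becomes aromatic.

Step 4
Reactants: 8 2-bromo-3-hydroxybenzaldehyde
Product: 9 2-bromo-3-(tert-butyldimethylsilyloxy)benzaldehyde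
Conditions: TBSCl, imidazole, DMF, rt
Reagents that add atoms: tert-butyldimethylsilyl chloride, CC(C)(C)[Si](C)(C)Cl
Why: Imidazole-promoted silylation of a phenol masks the acidic OH, which would otherwise consume the Grignard reagent in step 6 and protonate the ketene-acetal diene in step 8.

Step 5
Reactants: 9 2-bromo-3-(tert-butyldimethylsilyloxy)benzaldehyde; 10 tributyl(3-methylbut-2-enyl)stannane
Product: 11 3-(tert-butyldimethylsilyloxy)-2-(3-methylbut-2-enyl)benzaldehyde
Conditions: Pd(PPh3)4 (5 mol %), DMF, 95 °C, no fluoride additive
Reagents that add atoms: none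
Why: Stille cross-coupling: the ortho-formyl group activates the C–Br bond for oxidative addition and the allyl–palladium intermediate should reductively eliminate at its unsubstituted terminus to give the linear prenyl arene, while fluoride-free conditions spare the aryl silyl ether.

Step 6
Reactants: 11 3-(tert-butyldimethylsilyloxy)-2-(3-methylbut-2-enyl)benzaldehyde; 12 ethynylmagnesium bromide
Product: 13 1-[3-(tert-butyldimethylsilyloxy)-2-(3-methylbut-2-enyl)phenyl]prop-2-yn-1-ol (racemic)
Conditions: THF, 0 °C; aq NH4Cl
Reagents that add atoms: none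
Why: Grignard 1,2-addition of the acetylide to the aldehyde; the carbinol centre forms as a racemate, which does not matter because step 7 oxidises it to the ketone.

Step 7
Reactants: 13 1-[3-(tert-butyldimethylsilyloxy)-2-(3-methylbut-2-enyl)phenyl]prop-2-yn-1-ol
Product: 14 1-[3-(tert-butyldimethylsilyloxy)-2-(3-methylbut-2-enyl)phenyl]prop-2-yn-1-one
Conditions: activated MnO2, CH2Cl2, rt; filtration through Celite
Reagents that add atoms: none
Why: Manganese dioxide oxidation is selective for the benzylic–propargylic carbinol and needs only filtration as work-up, which suits the electrophilic terminal ynone and leaves the prenyl olefin and the silyl ether untouched.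

Step 8
Reactants: 7 (1Z,3Z)-1-methoxy-7-methyl-1,3-bis(trimethylsilyloxy)octa-1,3,6-triene; 14 1-[3-(tert-butyldimethylsilyloxy)-2-(3-methylbut-2-enyl)phenyl]prop-2-yn-1-one
Product: 17 cudraphenone B ring-B tert-butyldimethylsilyl ether, via cyclohexa-1,4-diene cycloadduct 15 (not isolated), via ring-A bis(trimethylsilyl) ether 16 (not isolated)
Conditions: 7 (1.5 equiv), toluene, 0 °C→rt; then 0.5 M aq HCl, THF, 0 °C
Reagents that add atoms: none
Why: The prenyl-substituted C4 of diene 7, its most electron-rich position, attacks the unsubstituted β-carbon of ynone 14 and the ketene-acetal carbon C1 closes onto the α-carbon in an asynchronous, thermally allowed [4+2] cycloaddition that gives cyclohexa-1,4-diene 15. 1,4-Elimination of methanol from 15 (methoxy group from the acetal carbon, hydrogen from the doubly allylic prenyl-bearing carbon) gives arene 16, whose two labile aryl trimethylsilyl ethers are hydrolysed in the brief, cold acidic work-up while the bulkier aryl TBS ether stays on. The closest known reaction type is the benzannulation of 1-alkoxy-1-silyloxy dienes (vinylketene acetals) with acetylenic ketones and esters, which gives resorcinol derivatives with this orientation and with the oxygen of the ketene acetal left as a free hydroxyl. Ring A is closed by an intermolecular Diels–Alder cycloaddition that forms its C1–C2 and C5–C6 bonds in one operation, and no stereocentre has to be controlled because the two sp3 centres of 15 are flattened on aromatisation. The step needs regioselectivity, secured by the matched polarisation of the donor-substituted diene and the acceptor-substituted alkyne, and chemoselectivity for the alkyne over the ketone carbonyl and the two prenyl olefins, secured by the absence of a Lewis acid (no Michael–aldol closure to a biaryl salicylate) and by the unactivated nature of the prenyl double bonds.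

Step 9
Reactants: 17 cudraphenone B ring-B tert-butyldimethylsilyl ether
Product: 18 cudraphenone B
Conditions: TBAF, AcOH, THF, 0 °C
Reagents that add atoms: none
Why: Fluoride-induced cleavage of the aryl silyl ether (Si–F bond formation), buffered with acetic acid so that the acidic resorcinol is not exposed to basic fluoride and no strong acid is present that could cyclise the ortho-prenyl phenols to chromans.

Compound list
1 | methyl acetoacetate | CC(=O)CC(=O)OC | starting material
2 | prenyl bromide (1-bromo-3-methylbut-2-ene) | CC(C)=CCBr | starting material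
3 | sodium lithium dianion of methyl acetoacetate | [Na+].[Li+].C=C([O-])C=C([O-])OC | intermediate
4 | methyl 7-methyl-3-oxooct-6-enoate | COC(=O)CC(=O)CCC=C(C)C | intermediate
5 | methyl 7-methyl-3-(trimethylsilyloxy)octa-2,6-dienoate (2E/2Z mixture; this geometry is not carried forward) | COC(=O)C=C(O[Si](C)(C)C)CCC=C(C)C | intermediate
6 | lithium 1-methoxy-7-methyl-3-(trimethylsilyloxy)octa-1,3,6-trien-1-olate | [Li+].COC([O-])=CC(O[Si](C)(C)C)=CCC=C(C)C | intermediate
7 | (1Z,3Z)-1-methoxy-7-methyl-1,3-bis(trimethylsilyloxy)octa-1,3,6-triene | CO/C(O[Si](C)(C)C)=C/C(O[Si](C)(C)C)=C/CC=C(C)C | intermediate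
8 | 2-bromo-3-hydroxybenzaldehyde | O=Cc1cccc(O)c1Br | starting material
9 | 2-bromo-3-(tert-butyldimethylsilyloxy)benzaldehyde | O=Cc1cccc(O[Si](C)(C)C(C)(C)C)c1Br | intermediate
10 | tributyl(3-methylbut-2-enyl)stannane | CCCC[Sn](CCCC)(CCCC)CC=C(C)C | starting material
11 | 3-(tert-butyldimethylsilyloxy)-2-(3-methylbut-2-enyl)benzaldehyde | O=Cc1cccc(O[Si](C)(C)C(C)(C)C)c1CC=C(C)C | intermediate
12 | ethynylmagnesium bromide | C#C[Mg]Br | starting material
13 | 1-[3-(tert-butyldimethylsilyloxy)-2-(3-methylbut-2-enyl)phenyl]prop-2-yn-1-ol (racemic) | C#CC(O)c1cccc(O[Si](C)(C)C(C)(C)C)c1CC=C(C)C | intermediate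
14 | 1-[3-(tert-butyldimethylsilyloxy)-2-(3-methylbut-2-enyl)phenyl]prop-2-yn-1-one | C#CC(=O)c1cccc(O[Si](C)(C)C(C)(C)C)c1CC=C(C)C | intermediate
15 | [3-(tert-butyldimethylsilyloxy)-2-(3-methylbut-2-enyl)phenyl][6-methoxy-3-(3-methylbut-2-enyl)-4,6-bis(trimethylsilyloxy)cyclohexa-1,4-dien-1-yl]methanone (mixture of diastereomers, racemic) | COC1(O[Si](C)(C)C)C=C(O[Si](C)(C)C)C(CC=C(C)C)C=C1C(=O)c1cccc(O[Si](C)(C)C(C)(C)C)c1CC=C(C)C | intermediate
16 | [3-(tert-butyldimethylsilyloxy)-2-(3-methylbut-2-enyl)phenyl][5-(3-methylbut-2-enyl)-2,4-bis(trimethylsilyloxy)phenyl]methanone | CC(C)=CCc1cc(C(=O)c2cccc(O[Si](C)(C)C(C)(C)C)c2CC=C(C)C)c(O[Si](C)(C)C)cc1O[Si](C)(C)C | intermediate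
17 | [3-(tert-butyldimethylsilyloxy)-2-(3-methylbut-2-enyl)phenyl][2,4-dihydroxy-5-(3-methylbut-2-enyl)phenyl]methanone (cudraphenone B ring-B TBS ether) | CC(C)=CCc1cc(C(=O)c2cccc(O[Si](C)(C)C(C)(C)C)c2CC=C(C)C)c(O)cc1O | intermediate
18 | cudraphenone B, [2,4-dihydroxy-5-(3-methylbut-2-enyl)phenyl][3-hydroxy-2-(3-methylbut-2-enyl)phenyl]methanone (achiral) | CC(C)=CCc1cc(C(=O)c2cccc(O)c2CC=C(C)C)c(O)cc1O | target

Total step count: 9. Longest linear sequence: 6 steps (steps 4 to 9, from 8 to 18); the diene branch (steps 1 to 3) joins at step 8.

Steps most likely to fail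

Step 8. The diene may add in conjugate fashion without closing the ring, or close onto the ketone carbonyl to a biaryl salicylate. The cycloadduct may also lose silanol in place of methanol, which would leave a 2-methyl ether, or the ynone may oligomerise before it is intercepted. The fallback sets out from aldehyde 11, joins the two rings by carbonyl addition and comes back to the route at 17. 4,6-Dibromoresorcinol F1 (purchased) would be converted with MOMCl and i-Pr2NEt into 1,5-dibromo-2,4-bis(methoxymethoxy)benzene F2. One bromine–lithium exchange (n-BuLi, −78 °C), transmetalation to copper (CuBr·SMe2) and alkylation with prenyl bromide 2 should give 1-bromo-2,4-bis(methoxymethoxy)-5-(3-methylbut-2-enyl)benzene F3. A second exchange and addition of the aryllithium to 11 should give [2,4-bis(methoxymethoxy)-5-(3-methylbut-2-enyl)phenyl][3-(tert-butyldimethylsilyloxy)-2-(3-methylbut-2-enyl)phenyl]methanol F4. MnO2 oxidation should give [2,4-bis(methoxymethoxy)-5-(3-methylbut-2-enyl)phenyl][3-(tert-butyldimethylsilyloxy)-2-(3-methylbut-2-enyl)phenyl]methanone F5. Mild methanolysis of the two MOM ethers (dilute HCl in MeOH, rt), which the more acid-stable aryl TBS ether should survive, returns to 17. Should the silyl ether also be lost, the product is 18 itself.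

Step 5. The prenyl unit may be transposed during transmetalation and reductive elimination, giving the branched 1,1-dimethylallyl isomer, and coupling at the doubly ortho-substituted bromide may be sluggish. The fallback sets out from 9 and comes back at 11. Stille coupling of 9 with the smaller, regiochemically unambiguous allyltributylstannane (Pd(PPh3)4, DMF) should give 2-allyl-3-(tert-butyldimethylsilyloxy)benzaldehyde F6. Cross-metathesis of F6 with an excess of 2-methylbut-2-ene (second-generation ruthenium benzylidene catalyst, CH2Cl2, 40 °C) then builds the trisubstituted olefin and gives 11.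

Step 7. The terminal ynone may be lost by conjugate addition or oligomerisation on the oxidant surface or during isolation. The fallback sets out from 11 and comes back at 14, carrying the alkyne in C-silylated form until just before use. Lithium trimethylsilylacetylide (from ethynyltrimethylsilane and n-BuLi, THF, −78 °C) should add to 11 to give 1-[3-(tert-butyldimethylsilyloxy)-2-(3-methylbut-2-enyl)phenyl]-3-(trimethylsilyl)prop-2-yn-1-ol F7. MnO2 oxidation should give the robust, chromatographable 1-[3-(tert-butyldimethylsilyloxy)-2-(3-methylbut-2-enyl)phenyl]-3-(trimethylsilyl)prop-2-yn-1-one F8. Brief treatment with catalytic borax in aqueous methanol at rt removes the alkynyl silyl group to give 14, which is taken straight into step 8.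

Further compounds
F1 | step 8 | 4,6-dibromoresorcinol (4,6-dibromobenzene-1,3-diol; purchased) | Oc1cc(O)c(Br)cc1Br
F2 | step 8 | 1,5-dibromo-2,4-bis(methoxymethoxy)benzene | COCOc1cc(OCOC)c(Br)cc1Br
F3 | step 8 | 1-bromo-2,4-bis(methoxymethoxy)-5-(3-methylbut-2-enyl)benzene | COCOc1cc(OCOC)c(CC=C(C)C)cc1Br
F4 | step 8 | [2,4-bis(methoxymethoxy)-5-(3-methylbut-2-enyl)phenyl][3-(tert-butyldimethylsilyloxy)-2-(3-methylbut-2-enyl)phenyl]methanol (racemic) | COCOc1cc(OCOC)c(CC=C(C)C)cc1C(O)c1cccc(O[Si](C)(C)C(C)(C)C)c1CC=C(C)C
F5 | step 8 | [2,4-bis(methoxymethoxy)-5-(3-methylbut-2-enyl)phenyl][3-(tert-butyldimethylsilyloxy)-2-(3-methylbut-2-enyl)phenyl]methanone | COCOc1cc(OCOC)c(CC=C(C)C)cc1C(=O)c1cccc(O[Si](C)(C)C(C)(C)C)c1CC=C(C)C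
F6 | step 5 | 2-allyl-3-(tert-butyldimethylsilyloxy)benzaldehyde | C=CCc1c(C=O)cccc1O[Si](C)(C)C(C)(C)C
F7 | step 7 | 1-[3-(tert-butyldimethylsilyloxy)-2-(3-methylbut-2-enyl)phenyl]-3-(trimethylsilyl)prop-2-yn-1-ol (racemic) | C[Si](C)(C)C#CC(O)c1cccc(O[Si](C)(C)C(C)(C)C)c1CC=C(C)C
F8 | step 7 | 1-[3-(tert-butyldimethylsilyloxy)-2-(3-methylbut-2-enyl)phenyl]-3-(trimethylsilyl)prop-2-yn-1-one | C[Si](C)(C)C#CC(=O)c1cccc(O[Si](C)(C)C(C)(C)C)c1CC=C(C)C
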